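(The earlier runs and the new flask are calculated for an exercise; the scatter is artificial.)

J is the one thing read here, so I work from its slope.

| flask | E | Z | L | time |
|---|---|---|---|---|
| Saturday's | 0.800 M | 0.880 M | 0.0240 M |  |
| Tuesday's | 0.400 M | 0.880 M | 0.0240 M |  |
| Thursday's | 0.800 M | 0.290 M | 0.00790 M | 3.4 h |

| Saturday's run: time / h | Saturday's run: [J] / M | Tuesday's run: time / h | Tuesday's run: [J] / M |
|---|---|---|---|
| 0.68 | 0.1318 | 0.68 | 0.1032 |
| 1.4 | 0.2622 | 1.4 | 0.1938 |
| 2.0 | 0.3530 | 2.0 | 0.2484 |
| 2.7 | 0.4350 | 2.7 | 0.2919 |
| 3.4 | 0.4928 | 3.4 | 0.3280 |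

(standard deviation of a reading: 0.002 M)

- reaction order in [E] at the outset, round the charge of the Saturday's run, defined at two percent of the E turned into J (one fixed amount of J, the same in the runs compared)
- J in the Thursday's run at 3.4 h, as a share of the E charged

- Overall: E + Z -> J, with L as catalyst.
- Constant volume, constant temperature.
- A reading of a species includes what of it is bound.
- An order is taken over about fifteen percent of the charge, up and down.

Tuesday's first reading over Saturday's, with E halved, gives a mean order of 0.353 between the two charges. I take that as my ceiling for the order at Saturday's charge, and zero as my floor.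

For Thursday's flask I carry one quantity. Saturday's first interval gives 9.92 M⁻¹ h⁻¹ for w, the rate of making J per unit of cZ and per unit of cL, with cZ taken at its interval mean. Saturday's last interval gives 8.27 M⁻¹ h⁻¹. I assume that Thursday's w lies between these two readings. Z is the limiting reagent in Thursday's flask, with 0.290 M against 0.800 M of E. The product of w, cL and time is 0.266 with the higher w and 0.222 with the lower. Higher w with cZ held at its charge gives a top of 9.64 % of the E charged. Lower w with cZ held at that top's end value gives a floor of 5.91 %.

To tighten this, I replace the falling cZ by its mean, the charge minus half the J made. The bracket becomes 7.25 % to 8.52 %. Exponential decay of cZ at the higher w gives 8.47 %, against 8.52 % from the mean.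

The forecast says 8.5 % (range 6.5 % to 12 %), at my top edge, and 0.05 for the order (range −0.25 to 0.3). Like mine, it scales with cL, “though L's order is untested”.

The flask gives 7.91 % for Thursday's flask and 0.20 for the order, both inside my brackets. At equal J, Tuesday's flask, with half the E, runs at 0.84 of the rate of Saturday's flask.

    L + E ⇌ LE, settled at all times (6.980 M⁻¹)
    LE + Z → J + L + G (10.98 M⁻¹ h⁻¹)
    E + Z + J → 2 J (0.7668 M⁻² h⁻¹)
    LE → Qe + E (0.2311 h⁻¹)

Thursday's result is 0.0633 M of J, which through the mean-cZ rule means w = 9.12 M⁻¹ h⁻¹, lower than the 9.92 M⁻¹ h⁻¹ of Saturday's first interval and higher than the 8.27 M⁻¹ h⁻¹ of Saturday's last interval. Tuesday's rate of 0.17 M h⁻¹, at two percent of Saturday's E turned, gives w = 7.96 M⁻¹ h⁻¹.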